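**Retrosynthetic overview**

1. The target is ent-epiafzelechin-(4β→8)-epiafzelechin-(4α→8)-ent-epiafzelechin-4α-ol. The last disconnection removes twelve benzyl ethers, and each all-cis (2,3-cis-3,4-cis) heterocycle goes back to a 2,4-diarylchroman-3-one whose C2, C3 and C4 are set together by hydrogenation with dynamic kinetic resolution (opposite catalyst antipodes for the middle and upper units).
2. Each chroman-3-one comes from a 3-silyloxy-4-arylcoumarin by Grignard addition of ring B at C2 and hydride transfer to the flavylium ion.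
3. Key disconnection: the upper heterocycle (O1, C2, C3, C4, C4a, C8a) is made by one-carbon ring expansion of the five-membered ring of 4,6-bis(benzyloxy)benzofuran-2,3-dione with the aryldiazomethane derived from the C8 aldehyde of the lower dimer. The diazo carbon becomes C4 and carries the C4–C8 interflavan bond with it.
4. Enabling feature: in the benzofurandione ring (O1–C2(=O)–C3(=O)–C3a–C7a) the C3 ketone is activated by the adjacent lactone carbonyl, and its aryl neighbour C3a is ortho/para to three oxygens (O1, 4-O, 6-O), so C3a migrates to the diazonium carbon as N2 leaves.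
5. Ring order: the A rings come from 3,5-bis(benzyloxy)phenol. The lower ring C is built first (same module with TMSCHN2; C4–O by DDQ), then the middle ring C, then the upper ring C (key step). The B rings enter as one aryl Grignard reagent.

Key step: step 21

**Conventions and assumptions**

- Ar = 4-(benzyloxy)phenyl; Bn = benzyl; TBS = tert-butyldimethylsilyl.
- L = (2S,3S,4R)-3,4,5,7-tetrakis(benzyloxy)-2-Ar-chroman-8-yl (lower unit; 2,3-cis, 3,4-trans).
- M = (2R,3R)-3,5,7-tris(benzyloxy)-2-Ar-4-L-chroman-8-yl with H-2, H-3 and H-4 all cis (middle unit; L is cis to the 3-oxygen).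
- Assumption: the sense of induction of RuCl2(Xyl-SDP)(DPEN) on chroman-3-one 11 (step 7) is taken by analogy with cis-2-arylcyclohexanols. Both catalyst antipodes are available, so an opposite sense would only exchange which antipode is used in that step. In steps 16 and 25 the catalyst enantiomer that gives the drawn alcohol is chosen by trial.
- Remark: the hindered aryl–heteroaryl bond in 19–23 and 32–36 may give atropisomers; they converge once C4 becomes tetrahedral and epimerisable (24, 37). Centres drawn without descriptors (8, 11, 21, 24, 34, 37) are racemic or labile.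
- 3,5-Bis(benzyloxy)phenol and [4-(benzyloxy)phenyl]magnesium bromide (THF solution) are taken as commercial.

**Route**

Step 1
Reactants: 1 3,5-bis(benzyloxy)phenol
Product: 2 2-bromo-3,5-bis(benzyloxy)phenol
Conditions: NBS (1.0 equiv), i-Pr2NH (10 mol %), CH2Cl2, −78 → 0 °C
Reagents that add atoms: N-bromosuccinimide, O=C1CCC(=O)N1Br
Why: Amine-catalysed ortho-selective bromination of a phenol, in which the hydrogen-bonded N-bromoamine should deliver bromine next to the OH rather than between the two ether groups.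

Step 2
Reactants: 2 2-bromo-3,5-bis(benzyloxy)phenol
Product: 3 7-bromo-4,6-bis(benzyloxy)benzofuran-2,3-dione
Conditions: (COCl)2 (1.5 equiv), ClCH2CH2Cl, 0 → 70 °C
Reagents that add atoms: oxalyl chloride, O=C(Cl)C(=O)Cl
Why: O-acylation to the aryl chlorooxalate followed by intramolecular Friedel–Crafts acylation at the only free ortho carbon, which is ortho/para to both benzyloxy groups (the known coumarandione synthesis from 3,5-dialkoxyphenols).

Step 3
Reactants: 3 7-bromo-4,6-bis(benzyloxy)benzofuran-2,3-dione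
Product: 5 8-bromo-5,7-bis(benzyloxy)-3-hydroxy-2H-chromen-2-one, via trimethylsilyl enol ether 4 (not isolated)
Conditions: TMSCHN2 (1.2 equiv), Sc(OTf)3 (5 mol %), CH2Cl2, −40 → 0 °C; then 1 M aq. citric acid, THF, rt
Reagents that add atoms: (trimethylsilyl)diazomethane, C[Si](C)(C)C=[N+]=[N-]
Why: Eistert-type diazoalkane ring expansion of a cyclic 1,2-dione (as known for isatins): attack at the C3 ketone, 1,2-shift of the electron-rich aryl carbon with loss of N2 and a 1,3-silyl shift should give the coumarin silyl enol ether, which the acidic work-up hydrolyses.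

Step 4
Reactants: 5 8-bromo-5,7-bis(benzyloxy)-3-hydroxy-2H-chromen-2-one
Product: 6 8-bromo-5,7-bis(benzyloxy)-3-(TBSO)-2H-chromen-2-one
Conditions: TBSCl (1.2 equiv), imidazole (2.5 equiv), DMF, rt
Reagents that add atoms: tert-butyldimethylsilyl chloride, CC(C)(C)[Si](C)(C)Cl
Why: O-silylation of the acidic enol masks it for the Grignard addition and keeps C3 at the enol oxidation level.

Step 5
Reactants: 6 8-bromo-5,7-bis(benzyloxy)-3-(TBSO)-2H-chromen-2-one; 7 [4-(benzyloxy)phenyl]magnesium bromide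
Product: 8 racemic 8-bromo-5,7-bis(benzyloxy)-2-Ar-3-(TBSO)-2H-chromen-2-ol
Conditions: 7 (1.15 equiv, 1.0 M in THF), THF, −78 → −30 °C; then pH 7 phosphate buffer
Reagents that add atoms: none
Why: 1,2-Addition of an aryl Grignard reagent to the coumarin lactone carbonyl (the classical coumarin-to-flavylium route); the magnesium lactolate should resist a second addition at low temperature.

Step 6
Reactants: 8 racemic 8-bromo-5,7-bis(benzyloxy)-2-Ar-3-(TBSO)-2H-chromen-2-ol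
Product: 11 racemic 8-bromo-5,7-bis(benzyloxy)-2-Ar-chroman-3-one, via flavylium acetate 9 (not isolated), via silyl enol ether 10 (not isolated)
Conditions: Hantzsch ester (1.3 equiv), AcOH (2 equiv), CH2Cl2, 0 °C → rt; then Bu4NF (1.1 equiv), THF, 0 °C
Reagents that add atoms: none
Why: Acetic acid should ionise the lactol to the 3-silyloxyflavylium ion, which accepts hydride from the dihydropyridine at C4 (transfer hydrogenation of benzopyrylium ions); buffered fluoride then unveils the ketone, which the Hantzsch ester does not reduce.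

Step 7
Reactants: 11 racemic 8-bromo-5,7-bis(benzyloxy)-2-Ar-chroman-3-one
Product: 12 (2S,3S)-8-bromo-5,7-bis(benzyloxy)-2-Ar-chroman-3-ol (2,3-cis)
Conditions: RuCl2[(S)-Xyl-SDP][(R,R)-DPEN] (1 mol %), KOtBu (10 mol %), H2 (50 atm), i-PrOH/toluene, 25 °C
Reagents that add atoms: none
Why: Noyori-type asymmetric hydrogenation with dynamic kinetic resolution of a racemic α-aryl cyclic ketone: base racemises C2 through the enolate while the catalyst should reduce one enantiomer from the face that leaves OH axial and cis to the equatorial aryl group, setting C2 and C3.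

Step 8
Reactants: 12 (2S,3S)-8-bromo-5,7-bis(benzyloxy)-2-Ar-chroman-3-ol
Product: 13 (2S,3S,4R)-4,5,7-tris(benzyloxy)-8-bromo-2-Ar-chroman-3-ol (3,4-trans)
Conditions: DDQ (2 equiv), BnOH (5 equiv), CH2Cl2, rt
Reagents that add atoms: benzyl alcohol, OCc1ccccc1
Why: DDQ-mediated C4–H oxidation of a 5,7-dialkoxyflavan (hydride abstraction to the cation stabilised by ring A), known for benzylated flavan-3-ols; benzyl alcohol should add to the face opposite the cis 2-aryl and 3-hydroxy groups, setting C4 trans to O-3.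

Step 9
Reactants: 13 (2S,3S,4R)-4,5,7-tris(benzyloxy)-8-bromo-2-Ar-chroman-3-ol
Product: 14 (2S,3S,4R)-3,4,5,7-tetrakis(benzyloxy)-8-bromo-2-Ar-chroman (L–Br)
Conditions: NaH (1.5 equiv), BnBr (1.5 equiv), Bu4NI (cat.), DMF, 0 °C → rt
Reagents that add atoms: benzyl bromide, BrCc1ccccc1
Why: Williamson etherification protects the secondary alcohol before the organolithium and Grignard steps.

Step 10
Reactants: 14 L–Br
Product: 16 (2S,3S,4R)-3,4,5,7-tetrakis(benzyloxy)-2-Ar-chroman-8-carbaldehyde (L–CHO), via aryllithium 15 (not isolated)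
Conditions: n-BuLi (1.1 equiv), THF, −78 °C; DMF (3 equiv), −78 → 0 °C; H2O
Reagents that add atoms: N,N-dimethylformamide, CN(C)C=O
Why: Bromine–lithium exchange at C8 and formylation with DMF install the carbon that becomes C4 of the middle unit, with the position fixed by the bromine carried from step 1.

Step 11
Reactants: 16 L–CHO
Product: 17 (E)-hydrazone of L–CHO
Conditions: N2H4·H2O (10 equiv), EtOH/THF (1:1), 50 °C
Reagents that add atoms: hydrazine, NN
Why: Condensation with excess hydrazine gives the free hydrazone and suppresses azine formation.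

Step 12
Reactants: 17 (E)-hydrazone of L–CHO; 3 7-bromo-4,6-bis(benzyloxy)benzofuran-2,3-dione
Product: 19 8-bromo-5,7-bis(benzyloxy)-3-hydroxy-4-L-2H-chromen-2-one, via diazoalkane 18 (not isolated)
Conditions: MnO2 (10 equiv), MgSO4, CH2Cl2, 0 °C, filtered cold through Celite; filtrate added over 1 h to 3 (1.5 equiv), CH2Cl2, 0 °C → rt
Reagents that add atoms: none
Why: The same diazoalkane ring expansion of the 1,2-dione as in step 3, now with the electron-rich aryldiazomethane from MnO2 dehydrogenation of the hydrazone; no Lewis acid is used, so the C4 benzyl ether of L should not ionise.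

Step 13
Reactants: 19 8-bromo-5,7-bis(benzyloxy)-3-hydroxy-4-L-2H-chromen-2-one
Product: 20 8-bromo-5,7-bis(benzyloxy)-4-L-3-(TBSO)-2H-chromen-2-one
Conditions: TBSCl (1.5 equiv), imidazole (3 equiv), DMF, rt
Reagents that add atoms: tert-butyldimethylsilyl chloride, CC(C)(C)[Si](C)(C)Cl
Why: O-silylation of the only free hydroxyl, the acidic coumarin enol.

Step 14
Reactants: 20 8-bromo-5,7-bis(benzyloxy)-4-L-3-(TBSO)-2H-chromen-2-one; 7 [4-(benzyloxy)phenyl]magnesium bromide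
Product: 21 8-bromo-5,7-bis(benzyloxy)-2-Ar-4-L-3-(TBSO)-2H-chromen-2-ol (C2 epimers)
Conditions: 7 (1.2 equiv), THF, −78 → −20 °C; then pH 7 phosphate buffer
Reagents that add atoms: none
Why: 1,2-Addition of the aryl Grignard reagent to the lactone carbonyl as in step 5; C4 is fully substituted, so conjugate addition is excluded.

Step 15
Reactants: 21 8-bromo-5,7-bis(benzyloxy)-2-Ar-4-L-3-(TBSO)-2H-chromen-2-ol
Product: 24 8-bromo-5,7-bis(benzyloxy)-2-Ar-4-L-chroman-3-one (C2 and C4 labile), via flavylium acetate 22 (not isolated), via silyl enol ether 23 (not isolated)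
Conditions: Hantzsch ester (1.3 equiv), AcOH (2 equiv), CH2Cl2, 0 °C → rt; then Bu4NF (1.1 equiv), THF, 0 °C
Reagents that add atoms: none
Why: Ionisation to the 4-aryl-3-silyloxyflavylium ion and hydride transfer from the Hantzsch ester as in step 6; the regiochemistry of hydride transfer is erased when fluoride unveils the ketone, and two equivalents of acetic acid should be too weak to ionise the C4 benzyl ether of L.

Step 16
Reactants: 24 8-bromo-5,7-bis(benzyloxy)-2-Ar-4-L-chroman-3-one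
Product: 25 (2R,3R)-8-bromo-5,7-bis(benzyloxy)-2-Ar-4-L-chroman-3-ol (H-2, H-3, H-4 all cis)
Conditions: RuCl2(Xyl-SDP)(DPEN) (2 mol %, matched ligand pair, the enantiomer that gives the (2R,3R)-alcohol), KOtBu (20 mol %), H2 (50 atm), i-PrOH/toluene, 25 °C
Reagents that add atoms: none
Why: Asymmetric hydrogenation with dynamic kinetic resolution of an α,α'-disubstituted cyclic ketone: C2 and C4 both epimerise through enolates, and the catalyst should reduce the epimer with both aryl groups equatorial from the equatorial direction, giving the axial 3-OH cis to both and setting C2, C3 and C4 together.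

Step 17
Reactants: 25 (2R,3R)-8-bromo-5,7-bis(benzyloxy)-2-Ar-4-L-chroman-3-ol
Product: 26 (2R,3R)-3,5,7-tris(benzyloxy)-8-bromo-2-Ar-4-L-chroman (M–Br)
Conditions: NaH (2 equiv), BnBr (2 equiv), Bu4NI (cat.), DMF, 0 °C → rt
Reagents that add atoms: benzyl bromide, BrCc1ccccc1
Why: Williamson etherification of the axial secondary alcohol before lithiation.

Step 18
Reactants: 26 M–Br
Product: 28 M–CHO (middle-unit 8-carbaldehyde), via aryllithium 27 (not isolated)
Conditions: n-BuLi (1.1 equiv), THF, −78 °C; DMF (3 equiv), −78 → 0 °C; H2O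
Reagents that add atoms: N,N-dimethylformamide, CN(C)C=O
Why: Bromine–lithium exchange and formylation as in step 10 place the future C4 of the upper unit on C8 of the middle unit.

Step 19
Reactants: 28 M–CHO
Product: 29 (E)-hydrazone of M–CHO
Conditions: N2H4·H2O (10 equiv), EtOH/THF (1:1), 50 °C
Reagents that add atoms: hydrazine, NN
Why: Hydrazone formation as in step 11.

Step 20
Reactants: 1 3,5-bis(benzyloxy)phenol
Product: 30 4,6-bis(benzyloxy)benzofuran-2,3-dione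
Conditions: (COCl)2 (1.5 equiv), ClCH2CH2Cl, 0 → 70 °C
Reagents that add atoms: oxalyl chloride, O=C(Cl)C(=O)Cl
Why: O-acylation and intramolecular Friedel–Crafts acylation as in step 2; the two ortho positions of 1 are equivalent.

Step 21
Reactants: 29 (E)-hydrazone of M–CHO; 30 4,6-bis(benzyloxy)benzofuran-2,3-dione
Product: 32 5,7-bis(benzyloxy)-3-hydroxy-4-M-2H-chromen-2-one, via diazoalkane 31 (not isolated)
Conditions: MnO2 (10 equiv), MgSO4, CH2Cl2, 0 °C, filtered cold through Celite; filtrate added over 1 h to 30 (2 equiv), CH2Cl2, 0 °C → rt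
Reagents that add atoms: none
Why: MnO2 dehydrogenates the hydrazone to the aryldiazomethane, whose nucleophilic carbon adds to the C3 ketone of 30 (the more electrophilic carbonyl of the 1,2-dione); in the diazonium alkoxide the aryl carbon C3a migrates from C3 to the diazonium carbon as N2 leaves, and the 4-aryl-chroman-2,3-dione tautomerises to the 3-hydroxycoumarin. The closest known reaction type is the Eistert (Tiffeneau–Demjanov-type) ring expansion of isatins and related cyclic 1,2-diones with aryldiazomethanes to 3-hydroxy-4-aryl-2-quinolones. One ring is closed, the six-membered pyranone O1–C2–C3–C4–C4a–C8a, by ring enlargement: one carbon is inserted between C3 and C3a of the five-membered benzofurandione through the 1,2-aryl shift, so the former formyl carbon of the middle unit becomes C4 and the C4–C8 interflavan bond is already in place. No stereocentre is created here (C4 is trigonal), and C2, C3 and C4 of this ring are set together in step 25. The step needs aryl rather than acyl migration and ring expansion rather than epoxide closure; the first is secured by the migrating carbon being ortho/para to three oxygens and by the poor migratory aptitude of the lactone carbonyl, and slow addition to excess 30 keeps the diazoalkane away from the acidic enol product.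

Step 22
Reactants: 32 5,7-bis(benzyloxy)-3-hydroxy-4-M-2H-chromen-2-one
Product: 33 5,7-bis(benzyloxy)-4-M-3-(TBSO)-2H-chromen-2-one
Conditions: TBSCl (1.5 equiv), imidazole (3 equiv), DMF, rt
Reagents that add atoms: tert-butyldimethylsilyl chloride, CC(C)(C)[Si](C)(C)Cl
Why: O-silylation of the only free hydroxyl, the coumarin enol.

Step 23
Reactants: 33 5,7-bis(benzyloxy)-4-M-3-(TBSO)-2H-chromen-2-one; 7 [4-(benzyloxy)phenyl]magnesium bromide
Product: 34 5,7-bis(benzyloxy)-2-Ar-4-M-3-(TBSO)-2H-chromen-2-ol (C2 epimers)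
Conditions: 7 (1.2 equiv), THF, −78 → −20 °C; then pH 7 phosphate buffer
Reagents that add atoms: none
Why: 1,2-Addition of the aryl Grignard reagent to the lactone carbonyl brings in ring B of the upper unit, as in steps 5 and 14.

Step 24
Reactants: 34 5,7-bis(benzyloxy)-2-Ar-4-M-3-(TBSO)-2H-chromen-2-ol
Product: 37 5,7-bis(benzyloxy)-2-Ar-4-M-chroman-3-one (C2 and C4 labile), via flavylium acetate 35 (not isolated), via silyl enol ether 36 (not isolated)
Conditions: Hantzsch ester (1.3 equiv), AcOH (2 equiv), CH2Cl2, 0 °C → rt; then Bu4NF (1.1 equiv), THF, 0 °C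
Reagents that add atoms: none
Why: Ionisation to the flavylium ion, hydride transfer from the Hantzsch ester and fluoride-induced release of the ketone as in step 15; the ketone is not reduced by the dihydropyridine.

Step 25
Reactants: 37 5,7-bis(benzyloxy)-2-Ar-4-M-chroman-3-one
Product: 38 (2S,3S)-5,7-bis(benzyloxy)-2-Ar-4-M-chroman-3-ol (H-2, H-3, H-4 all cis; upper ring 2S,3S,4R)
Conditions: RuCl2(Xyl-SDP)(DPEN) (2 mol %, matched ligand pair, the enantiomer that gives the (2S,3S)-alcohol), KOtBu (20 mol %), H2 (50 atm), i-PrOH/toluene, 25 °C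
Reagents that add atoms: none
Why: Asymmetric hydrogenation with dynamic kinetic resolution as in step 16: C2 and C4 equilibrate through enolates and the catalyst should reduce the diequatorial epimer from the equatorial direction, giving the axial 3-OH cis to both aryl groups in the (2S,3S) series.

Step 26
Reactants: 38 (2S,3S)-5,7-bis(benzyloxy)-2-Ar-4-M-chroman-3-ol
Product: 39 ent-epiafzelechin-(4β→8)-epiafzelechin-(4α→8)-ent-epiafzelechin-4α-ol (target)
Conditions: H2 (1 atm), Pd(OH)2/C (20 wt %), THF/MeOH (1:1), rt; filtered under argon, lyophilised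
Reagents that add atoms: none
Why: Neutral hydrogenolysis of nine aryl and three alkyl benzyl ethers; O–CH2Ph cleavage is expected to be faster than cleavage of the hindered secondary C4–O bond of the lower unit, and no stereocentre is touched.

**Compound list**

1 | 3,5-bis(benzyloxy)phenol | Oc1cc(OCc2ccccc2)cc(OCc2ccccc2)c1 | starting material
2 | 2-bromo-3,5-bis(benzyloxy)phenol | Oc1cc(OCc2ccccc2)cc(OCc2ccccc2)c1Br | intermediate
3 | 7-bromo-4,6-bis(benzyloxy)benzofuran-2,3-dione | O=C1Oc2c(Br)c(OCc3ccccc3)cc(OCc3ccccc3)c2C1=O | intermediate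
4 | 8-bromo-5,7-bis(benzyloxy)-3-(trimethylsilyloxy)-2H-chromen-2-one | O=C1Oc2c(Br)c(OCc3ccccc3)cc(OCc3ccccc3)c2C=C1O[Si](C)(C)C | intermediate
5 | 8-bromo-5,7-bis(benzyloxy)-3-hydroxy-2H-chromen-2-one | O=C1Oc2c(Br)c(OCc3ccccc3)cc(OCc3ccccc3)c2C=C1O | intermediate
6 | 8-bromo-5,7-bis(benzyloxy)-3-(tert-butyldimethylsilyloxy)-2H-chromen-2-one | O=C1Oc2c(Br)c(OCc3ccccc3)cc(OCc3ccccc3)c2C=C1O[Si](C)(C)C(C)(C)C | intermediate
7 | [4-(benzyloxy)phenyl]magnesium bromide | Br[Mg]c1ccc(OCc2ccccc2)cc1 | starting material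
8 | racemic 8-bromo-5,7-bis(benzyloxy)-2-[4-(benzyloxy)phenyl]-3-(tert-butyldimethylsilyloxy)-2H-chromen-2-ol | OC1(c2ccc(OCc3ccccc3)cc2)Oc2c(Br)c(OCc3ccccc3)cc(OCc3ccccc3)c2C=C1O[Si](C)(C)C(C)(C)C | intermediate
9 | 8-bromo-5,7-bis(benzyloxy)-2-[4-(benzyloxy)phenyl]-3-(tert-butyldimethylsilyloxy)chromenylium acetate | CC(C)(C)[Si](C)(C)Oc1cc2c(OCc3ccccc3)cc(OCc3ccccc3)c(Br)c2[o+]c1-c1ccc(OCc3ccccc3)cc1.CC(=O)[O-] | intermediate
10 | 8-bromo-5,7-bis(benzyloxy)-2-[4-(benzyloxy)phenyl]-3-(tert-butyldimethylsilyloxy)-4H-chromene | CC(C)(C)[Si](C)(C)OC1=C(c2ccc(OCc3ccccc3)cc2)Oc2c(Br)c(OCc3ccccc3)cc(OCc3ccccc3)c2C1 | intermediate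
11 | racemic 8-bromo-5,7-bis(benzyloxy)-2-[4-(benzyloxy)phenyl]chroman-3-one | O=C1Cc2c(OCc3ccccc3)cc(OCc3ccccc3)c(Br)c2OC1c1ccc(OCc3ccccc3)cc1 | intermediate
12 | (2S,3S)-8-bromo-5,7-bis(benzyloxy)-2-[4-(benzyloxy)phenyl]chroman-3-ol | Brc1c(OCc3ccccc3)cc(OCc3ccccc3)c2c1O[C@@H](c1ccc(OCc3ccccc3)cc1)[C@@H](O)C2 | intermediate
13 | (2S,3S,4R)-4,5,7-tris(benzyloxy)-8-bromo-2-[4-(benzyloxy)phenyl]chroman-3-ol | Brc1c(OCc3ccccc3)cc(OCc3ccccc3)c2c1O[C@@H](c1ccc(OCc3ccccc3)cc1)[C@@H](O)[C@@H]2OCc1ccccc1 | intermediate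
14 | (2S,3S,4R)-3,4,5,7-tetrakis(benzyloxy)-8-bromo-2-[4-(benzyloxy)phenyl]chroman (L–Br) | Brc1c(OCc3ccccc3)cc(OCc3ccccc3)c2c1O[C@@H](c1ccc(OCc3ccccc3)cc1)[C@@H](OCc1ccccc1)[C@@H]2OCc1ccccc1 | intermediate
15 | L–Li, the 8-lithio compound from 14 | [Li]c1c(OCc3ccccc3)cc(OCc3ccccc3)c2c1O[C@@H](c1ccc(OCc3ccccc3)cc1)[C@@H](OCc1ccccc1)[C@@H]2OCc1ccccc1 | intermediate
16 | (2S,3S,4R)-3,4,5,7-tetrakis(benzyloxy)-2-[4-(benzyloxy)phenyl]chroman-8-carbaldehyde (L–CHO) | O=Cc1c(OCc3ccccc3)cc(OCc3ccccc3)c2c1O[C@@H](c1ccc(OCc3ccccc3)cc1)[C@@H](OCc1ccccc1)[C@@H]2OCc1ccccc1 | intermediate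
17 | (E)-hydrazone of L–CHO | N/N=C/c1c(OCc3ccccc3)cc(OCc3ccccc3)c2c1O[C@@H](c1ccc(OCc3ccccc3)cc1)[C@@H](OCc1ccccc1)[C@@H]2OCc1ccccc1 | intermediate
18 | L–CH=N2, the 8-(diazomethyl) lower unit | [N-]=[N+]=Cc1c(OCc3ccccc3)cc(OCc3ccccc3)c2c1O[C@@H](c1ccc(OCc3ccccc3)cc1)[C@@H](OCc1ccccc1)[C@@H]2OCc1ccccc1 | intermediate
19 | 8-bromo-5,7-bis(benzyloxy)-3-hydroxy-4-L-2H-chromen-2-one | O=C1Oc2c(Br)c(OCc5ccccc5)cc(OCc5ccccc5)c2C(=C1O)c3c(OCc5ccccc5)cc(OCc5ccccc5)c4c3O[C@@H](c3ccc(OCc5ccccc5)cc3)[C@@H](OCc5ccccc5)[C@@H]4OCc5ccccc5 | intermediate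
20 | 8-bromo-5,7-bis(benzyloxy)-4-L-3-(tert-butyldimethylsilyloxy)-2H-chromen-2-one | O=C1Oc2c(Br)c(OCc5ccccc5)cc(OCc5ccccc5)c2C(=C1O[Si](C)(C)C(C)(C)C)c3c(OCc5ccccc5)cc(OCc5ccccc5)c4c3O[C@@H](c3ccc(OCc5ccccc5)cc3)[C@@H](OCc5ccccc5)[C@@H]4OCc5ccccc5 | intermediate
21 | 8-bromo-5,7-bis(benzyloxy)-2-[4-(benzyloxy)phenyl]-4-L-3-(tert-butyldimethylsilyloxy)-2H-chromen-2-ol (C2 epimers) | OC1(c6ccc(OCc5ccccc5)cc6)Oc2c(Br)c(OCc5ccccc5)cc(OCc5ccccc5)c2C(=C1O[Si](C)(C)C(C)(C)C)c3c(OCc5ccccc5)cc(OCc5ccccc5)c4c3O[C@@H](c3ccc(OCc5ccccc5)cc3)[C@@H](OCc5ccccc5)[C@@H]4OCc5ccccc5 | intermediate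
22 | 8-bromo-5,7-bis(benzyloxy)-2-[4-(benzyloxy)phenyl]-4-L-3-(tert-butyldimethylsilyloxy)chromenylium acetate | CC(C)(C)[Si](C)(C)Oc1c(-c3c(OCc5ccccc5)cc(OCc5ccccc5)c4c3O[C@@H](c3ccc(OCc5ccccc5)cc3)[C@@H](OCc5ccccc5)[C@@H]4OCc5ccccc5)c2c(OCc5ccccc5)cc(OCc5ccccc5)c(Br)c2[o+]c1-c1ccc(OCc5ccccc5)cc1.CC(=O)[O-] | intermediate
23 | 8-bromo-5,7-bis(benzyloxy)-2-[4-(benzyloxy)phenyl]-4-L-3-(tert-butyldimethylsilyloxy)-2H-chromene | CC(C)(C)[Si](C)(C)OC1=C(c3c(OCc5ccccc5)cc(OCc5ccccc5)c4c3O[C@@H](c3ccc(OCc5ccccc5)cc3)[C@@H](OCc5ccccc5)[C@@H]4OCc5ccccc5)c2c(OCc5ccccc5)cc(OCc5ccccc5)c(Br)c2OC1c1ccc(OCc5ccccc5)cc1 | intermediate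
24 | 8-bromo-5,7-bis(benzyloxy)-2-[4-(benzyloxy)phenyl]-4-L-chroman-3-one (C2 and C4 labile) | O=C1C(c3c(OCc5ccccc5)cc(OCc5ccccc5)c4c3O[C@@H](c3ccc(OCc5ccccc5)cc3)[C@@H](OCc5ccccc5)[C@@H]4OCc5ccccc5)c2c(OCc5ccccc5)cc(OCc5ccccc5)c(Br)c2OC1c1ccc(OCc5ccccc5)cc1 | intermediate
25 | (2R,3R)-8-bromo-5,7-bis(benzyloxy)-2-[4-(benzyloxy)phenyl]-4-L-chroman-3-ol, H-2, H-3 and H-4 all cis | C(c5ccccc5)Oc1ccc([C@H]2Oc3c(c(OCc5ccccc5)cc(OCc5ccccc5)c3Br)[C@@H](c3c(OCc5ccccc5)cc(OCc5ccccc5)c4c3O[C@@H](c3ccc(OCc5ccccc5)cc3)[C@@H](OCc5ccccc5)[C@@H]4OCc5ccccc5)[C@H]2O)cc1 | intermediate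
26 | (2R,3R)-3,5,7-tris(benzyloxy)-8-bromo-2-[4-(benzyloxy)phenyl]-4-L-chroman, all cis (M–Br) | C(c5ccccc5)Oc1ccc([C@H]2Oc3c(c(OCc5ccccc5)cc(OCc5ccccc5)c3Br)[C@@H](c3c(OCc5ccccc5)cc(OCc5ccccc5)c4c3O[C@@H](c3ccc(OCc5ccccc5)cc3)[C@@H](OCc5ccccc5)[C@@H]4OCc5ccccc5)[C@H]2OCc5ccccc5)cc1 | intermediate
27 | M–Li, the 8-lithio compound from 26 | C(c5ccccc5)Oc1ccc([C@H]2Oc3c(c(OCc5ccccc5)cc(OCc5ccccc5)c3[Li])[C@@H](c3c(OCc5ccccc5)cc(OCc5ccccc5)c4c3O[C@@H](c3ccc(OCc5ccccc5)cc3)[C@@H](OCc5ccccc5)[C@@H]4OCc5ccccc5)[C@H]2OCc5ccccc5)cc1 | intermediate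
28 | M–CHO, the middle-unit 8-carbaldehyde | C(c5ccccc5)Oc1ccc([C@H]2Oc3c(c(OCc5ccccc5)cc(OCc5ccccc5)c3C=O)[C@@H](c3c(OCc5ccccc5)cc(OCc5ccccc5)c4c3O[C@@H](c3ccc(OCc5ccccc5)cc3)[C@@H](OCc5ccccc5)[C@@H]4OCc5ccccc5)[C@H]2OCc5ccccc5)cc1 | intermediate
29 | (E)-hydrazone of M–CHO | C(c5ccccc5)Oc1ccc([C@H]2Oc3c(c(OCc5ccccc5)cc(OCc5ccccc5)c3/C=N/N)[C@@H](c3c(OCc5ccccc5)cc(OCc5ccccc5)c4c3O[C@@H](c3ccc(OCc5ccccc5)cc3)[C@@H](OCc5ccccc5)[C@@H]4OCc5ccccc5)[C@H]2OCc5ccccc5)cc1 | intermediate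
30 | 4,6-bis(benzyloxy)benzofuran-2,3-dione | O=C1Oc2cc(OCc3ccccc3)cc(OCc3ccccc3)c2C1=O | intermediate
31 | M–CH=N2, the 8-(diazomethyl) dimer | C(c5ccccc5)Oc1ccc([C@H]2Oc3c(c(OCc5ccccc5)cc(OCc5ccccc5)c3C=[N+]=[N-])[C@@H](c3c(OCc5ccccc5)cc(OCc5ccccc5)c4c3O[C@@H](c3ccc(OCc5ccccc5)cc3)[C@@H](OCc5ccccc5)[C@@H]4OCc5ccccc5)[C@H]2OCc5ccccc5)cc1 | intermediate
32 | 5,7-bis(benzyloxy)-3-hydroxy-4-M-2H-chromen-2-one | C(c5ccccc5)Oc1ccc([C@H]2Oc3c(c(OCc5ccccc5)cc(OCc5ccccc5)c3C3=C(O)C(=O)Oc4cc(OCc5ccccc5)cc(OCc5ccccc5)c34)[C@@H](c3c(OCc5ccccc5)cc(OCc5ccccc5)c4c3O[C@@H](c3ccc(OCc5ccccc5)cc3)[C@@H](OCc5ccccc5)[C@@H]4OCc5ccccc5)[C@H]2OCc5ccccc5)cc1 | intermediate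
33 | 5,7-bis(benzyloxy)-4-M-3-(tert-butyldimethylsilyloxy)-2H-chromen-2-one | C(c5ccccc5)Oc1ccc([C@H]2Oc3c(c(OCc5ccccc5)cc(OCc5ccccc5)c3C3=C(O[Si](C)(C)C(C)(C)C)C(=O)Oc4cc(OCc5ccccc5)cc(OCc5ccccc5)c34)[C@@H](c3c(OCc5ccccc5)cc(OCc5ccccc5)c4c3O[C@@H](c3ccc(OCc5ccccc5)cc3)[C@@H](OCc5ccccc5)[C@@H]4OCc5ccccc5)[C@H]2OCc5ccccc5)cc1 | intermediate
34 | 5,7-bis(benzyloxy)-2-[4-(benzyloxy)phenyl]-4-M-3-(tert-butyldimethylsilyloxy)-2H-chromen-2-ol (C2 epimers) | C(c5ccccc5)Oc1ccc([C@H]2Oc3c(c(OCc5ccccc5)cc(OCc5ccccc5)c3C3=C(O[Si](C)(C)C(C)(C)C)C(O)(c4ccc(OCc5ccccc5)cc4)Oc4cc(OCc5ccccc5)cc(OCc5ccccc5)c34)[C@@H](c3c(OCc5ccccc5)cc(OCc5ccccc5)c4c3O[C@@H](c3ccc(OCc5ccccc5)cc3)[C@@H](OCc5ccccc5)[C@@H]4OCc5ccccc5)[C@H]2OCc5ccccc5)cc1 | intermediate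
35 | 5,7-bis(benzyloxy)-2-[4-(benzyloxy)phenyl]-4-M-3-(tert-butyldimethylsilyloxy)chromenylium acetate | C(c5ccccc5)Oc1ccc([C@H]2Oc3c(c(OCc5ccccc5)cc(OCc5ccccc5)c3-c3c(O[Si](C)(C)C(C)(C)C)c(-c4ccc(OCc5ccccc5)cc4)[o+]c4cc(OCc5ccccc5)cc(OCc5ccccc5)c34)[C@@H](c3c(OCc5ccccc5)cc(OCc5ccccc5)c4c3O[C@@H](c3ccc(OCc5ccccc5)cc3)[C@@H](OCc5ccccc5)[C@@H]4OCc5ccccc5)[C@H]2OCc5ccccc5)cc1.CC(=O)[O-] | intermediate
36 | 5,7-bis(benzyloxy)-2-[4-(benzyloxy)phenyl]-4-M-3-(tert-butyldimethylsilyloxy)-2H-chromene | C(c5ccccc5)Oc1ccc([C@H]2Oc3c(c(OCc5ccccc5)cc(OCc5ccccc5)c3C3=C(O[Si](C)(C)C(C)(C)C)C(c4ccc(OCc5ccccc5)cc4)Oc4cc(OCc5ccccc5)cc(OCc5ccccc5)c34)[C@@H](c3c(OCc5ccccc5)cc(OCc5ccccc5)c4c3O[C@@H](c3ccc(OCc5ccccc5)cc3)[C@@H](OCc5ccccc5)[C@@H]4OCc5ccccc5)[C@H]2OCc5ccccc5)cc1 | intermediate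
37 | 5,7-bis(benzyloxy)-2-[4-(benzyloxy)phenyl]-4-M-chroman-3-one (C2 and C4 labile) | C(c5ccccc5)Oc1ccc([C@H]2Oc3c(c(OCc5ccccc5)cc(OCc5ccccc5)c3C3C(=O)C(c4ccc(OCc5ccccc5)cc4)Oc4cc(OCc5ccccc5)cc(OCc5ccccc5)c34)[C@@H](c3c(OCc5ccccc5)cc(OCc5ccccc5)c4c3O[C@@H](c3ccc(OCc5ccccc5)cc3)[C@@H](OCc5ccccc5)[C@@H]4OCc5ccccc5)[C@H]2OCc5ccccc5)cc1 | intermediate
38 | dodeca-O-benzyl trimer: (2S,3S)-5,7-bis(benzyloxy)-2-[4-(benzyloxy)phenyl]-4-M-chroman-3-ol, upper ring all cis (2S,3S,4R), upper 3-OH free | C(c5ccccc5)Oc1ccc([C@H]2Oc3c(c(OCc5ccccc5)cc(OCc5ccccc5)c3[C@H]3c4c(OCc5ccccc5)cc(OCc5ccccc5)cc4O[C@@H](c4ccc(OCc5ccccc5)cc4)[C@H]3O)[C@@H](c3c(OCc5ccccc5)cc(OCc5ccccc5)c4c3O[C@@H](c3ccc(OCc5ccccc5)cc3)[C@@H](OCc5ccccc5)[C@@H]4OCc5ccccc5)[C@H]2OCc5ccccc5)cc1 | intermediate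
39 | ent-epiafzelechin-(4β→8)-epiafzelechin-(4α→8)-ent-epiafzelechin-4α-ol: upper unit (2S,3S,4R), middle unit (2R,3R,4S), lower unit (2S,3S,4R)-flavan-3,4-diol, both interflavan bonds cis to the neighbouring 3-OH | Oc1ccc([C@H]2Oc3c(c(O)cc(O)c3[C@H]3c4c(O)cc(O)cc4O[C@@H](c4ccc(O)cc4)[C@H]3O)[C@@H](c3c(O)cc(O)c4c3O[C@@H](c3ccc(O)cc3)[C@@H](O)[C@@H]4O)[C@H]2O)cc1 | target

**Step count and risks**

Total step count: 26. Longest linear sequence: 25 (steps 1–19 and 21–26; step 20 is a one-step branch from 1).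

Steps most likely to fail:

1. Step 21 (key step). Addition of the di-ortho-substituted, electron-rich aryldiazomethane to the peri-shielded C3 ketone may be slow, so that azine formation or protonation of the diazoalkane by the acidic enol product wins. The diazonium alkoxide may also close to a spiro-epoxide, or acyl rather than aryl migration may occur. The fallback builds the same pyranone ring without ring expansion; it sets out from 26 and rejoins the route at 33. Bromide 26 is converted into aryllithium 27 as in step 18 (n-BuLi, THF, −78 °C) and added to 5,7-bis(benzyloxy)-2,2-dimethyl-4H-1,3-benzodioxin-4-one F1 (from commercial 5,7-dihydroxy-2,2-dimethyl-4H-1,3-benzodioxin-4-one, BnBr, K2CO3, DMF). Collapse of the adduct on work-up releases acetone and gives the 2-hydroxybenzophenone (2-hydroxy-4,6-bis(benzyloxy)phenyl)(M)methanone F2. Acylation of the phenol with (tert-butyldimethylsilyloxy)acetyl chloride (Et3N, DMAP, CH2Cl2) gives the aryl ester 3,5-bis(benzyloxy)-2-(M-carbonyl)phenyl (tert-butyldimethylsilyloxy)acetate F3. Intramolecular aldol condensation (Kostanecki-type coumarin synthesis; DBU, toluene, 80 °C) then closes the ring to silyl ether 33.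

2. Step 25. Epimerisation at the shielded C4 of the upper ring may be too slow, or the catalyst may be mismatched with the congested substrate, giving incomplete dynamic resolution or hydride delivery to the wrong carbonyl face. The fallback uses substrate control; it sets out from 37 and returns at 38. Ketone 37 is equilibrated with DBU to the 2,4-cis-diaryl epimer and reduced with LiBH(s-Bu)3 (THF, −78 °C), whose equatorial attack should give the axial, all-cis alcohol. This yields 38 together with the all-cis diastereomer of opposite upper-ring configuration F4, which is separated by chromatography and returned to 37 by Dess–Martin oxidation.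

3. Step 26. Hydrogenolytic cleavage of the benzylic C4–O bond of the lower unit (activated by its phloroglucinol ring A) may compete with O-debenzylation, the three hindered alkyl benzyl ethers may cleave incompletely, and traces of acid may ionise the liberated 3,4-diol. The fallback replaces catalytic hydrogenolysis by single-electron reductive debenzylation; it sets out from 38 and returns at 39. Treatment with lithium 4,4'-di-tert-butylbiphenylide (THF, −78 °C) cleaves each O–CH2Ph bond through the benzyl radical anion without a metal surface, and should leave the C4–O bond intact because the electron-rich ring A is a poor electron acceptor; a pH 6 buffer quench follows. This fallback makes no new compound (F0).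

Further compounds
F1 | step 21 | 5,7-bis(benzyloxy)-2,2-dimethyl-4H-1,3-benzodioxin-4-one | CC1(C)OC(=O)c2c(OCc3ccccc3)cc(OCc3ccccc3)cc2O1
F2 | step 21 | (2-hydroxy-4,6-bis(benzyloxy)phenyl)(M)methanone | C(c5ccccc5)Oc1ccc([C@H]2Oc3c(c(OCc5ccccc5)cc(OCc5ccccc5)c3C(=O)c4c(O)cc(OCc5ccccc5)cc4OCc5ccccc5)[C@@H](c3c(OCc5ccccc5)cc(OCc5ccccc5)c4c3O[C@@H](c3ccc(OCc5ccccc5)cc3)[C@@H](OCc5ccccc5)[C@@H]4OCc5ccccc5)[C@H]2OCc5ccccc5)cc1
F3 | step 21 | 3,5-bis(benzyloxy)-2-(M-carbonyl)phenyl (tert-butyldimethylsilyloxy)acetate | C(c5ccccc5)Oc1ccc([C@H]2Oc3c(c(OCc5ccccc5)cc(OCc5ccccc5)c3C(=O)c4c(OC(=O)CO[Si](C)(C)C(C)(C)C)cc(OCc5ccccc5)cc4OCc5ccccc5)[C@@H](c3c(OCc5ccccc5)cc(OCc5ccccc5)c4c3O[C@@H](c3ccc(OCc5ccccc5)cc3)[C@@H](OCc5ccccc5)[C@@H]4OCc5ccccc5)[C@H]2OCc5ccccc5)cc1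
F4 | step 25 | diastereomer of 38 with the upper ring all cis (2R,3R,4S) | C(c5ccccc5)Oc1ccc([C@H]2Oc3c(c(OCc5ccccc5)cc(OCc5ccccc5)c3[C@@H]3c4c(OCc5ccccc5)cc(OCc5ccccc5)cc4O[C@H](c4ccc(OCc5ccccc5)cc4)[C@@H]3O)[C@@H](c3c(OCc5ccccc5)cc(OCc5ccccc5)c4c3O[C@@H](c3ccc(OCc5ccccc5)cc3)[C@@H](OCc5ccccc5)[C@@H]4OCc5ccccc5)[C@H]2OCc5ccccc5)cc1
F0 | step 26 | none | none
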